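The earlier runs and the new flask are calculated from invented constants, noise included.

At the end of delta J reads 19.2% while Q has lost 14 percentage points, so J is more than Q gave up, and I take it that G turns Z into Q and that the two fall together.

| setting | theta | delta | gamma | flask |
|---|---|---|---|---|
| Q | 0.14 M | 0.14 M | 0.14 M | 0.14 M |
| Z | 0.14 M | 0.14 M | 0.14 M | 0.14 M |
| L | 2.5 equiv | 2.5 equiv | 2.5 equiv | 2.50 equiv |
| D | 0.5 mol% | 2 mol% | 1 mol% | 1 mol% |
| G | 1 mol% | 1 mol% | 0.5 mol% | 1 mol% |
| remark | run made earlier | run made earlier | run made earlier |  |
| time |  |  |  | 2.5 h |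

- theta (time / h: J / %, Q / %): 0.250: 4.6, 45.8; 0.333: 5.3, 46.2; 0.500: 6.4, 45.3; 0.833: 7.4, 45.1; 1.33: 7.6, 45.5; 2.00: 6.9, 45.3; 3.00: 7.5, 45.3
- delta (time / h: J / %, Q / %): 0.417: 17.2, 36.8; 0.833: 19.1, 36.3; 1.33: 20.0, 34.9; 1.50: 19.6, 35.6; 2.00: 19.4, 36.1; 2.50: 19.3, 35.0; 3.00: 19.2, 35.6
- gamma (time / h: J / %, Q / %): 0.667: 11.9, 41.6; 1.33: 12.3, 40.2; 2.00: 13.5, 40.7; 2.50: 13.1, 39.9; 3.00: 13.8, 40.0

(each reading ± 0.5 percentage points)

- D is single-handed; Q and Z are mirror images of each other, charged as a racemate, each of them at the stated concentration
- the earlier runs were read with a standard deviation of 0.5 percentage points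
- the reaction counts as stopped when no species that holds the Q and Z together changes by six tenths of a point or more over the second half of the time

* at 2.5 h, what has stopped the reaction, if anything has (L has run out first / forward and back rates have come level / it is still moving / all of Q has reacted / no working catalyst is left)
* amount of J at 2.5 h, in percent of the Q and Z together charged

But J stands still at a height that moves with D between theta and delta, which share their G, and the point where forward and back rates come level does not move with the amount of a catalyst, so I suppose that something ends the reaction on a clock of its own, with the loss pseudo-first-order in Q while the clock runs.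

Minus the natural log of the fraction of Q left at the last reading, scaled in proportion to D to the flask's 1 mol%, reads 0.197 in theta, 0.170 in delta and 0.223 in gamma, and their mean I call the exposure, 0.197.

My reckoning for the flask leaves 82.1% of Q and Z, and since J took 69.6% of the pooled loss in the three runs, it gives 12.4% of J, but it does not tell me what the clock is.

The forecast says 12.3%, between 11% and 13.8%, and no working catalyst is left: “The catalyst is therefore dying”.

    L + D + Q → D + J (k = 110 /M²/min)
    Q + G ⇌ Z + G, rate k2*[G]*[Q] forward; the back reaction follows from the equilibrium constant (k = 60.0 /M/min)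
    L + D + Z → D + E (k = 50.0 /M²/min)
    2 L → X (k = 0.840 /M/min)

The flask gives 12.7% of J at 2.5 h, and the answer is L has run out first: 0.089% of L remains, with D at 100%. At the start the reaction of 2 L to X uses L 27 times as fast as the step to J. The exposure read from this flask's Q, 81% of its charge, is 0.206, beside my 0.197. For the neighbour with 0.4 mol% of D, my exposure gives 5.27% of J; that neighbour holds 6.52%, with its Q at 90% of charge, which scaled to 1 mol% of D is an exposure of 0.250.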